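**Plan**

Ring positions follow 1,2-dihydronaphthalene: C1 carries the aryl group, C2 the acetoxymethyl group, C3 the formyl group, C4 is the =CH, C8 carries OMe, and C8a lies between C1 and C8.
Retrosynthesis: after masking both phenols as silyl ethers, C3=C4 and C1–C8a are cut together. This gives a vanillin-derived aldehyde (ring A with its C4 carbon, SiMe3 on the future C8a) and a cyclopropane carbaldehyde in which C1 and C3 are joined by a temporary bond. The cyclopropane is cut at C3–C1/C3–C2 to an (E)-cinnamyl diazoacetate made from methyl ferulate.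
Enabling feature: C1 bears a 4-oxygenated aryl group (latent p-quinone methide, donor) and C3, two atoms away, bears the formyl group (acceptor), which is the retron of a donor–acceptor cyclopropane. On ring A the aldehyde carbon C4 is ortho to C8a, the OMe-flanked carbon that directed lithiation can reach.
Forward: the three-membered ring and a temporary lactone are made first (step 4), the lactone is opened to the formyl/acetoxymethyl cyclopropane, the six-membered carbocycle is closed in one operation onto the preformed benzene ring A (step 9), and desilylation ends the route.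
Stereochemistry: C2 comes from the catalyst-controlled cyclopropanation (step 4). C1 is set in step 9, trans to the C2 substituent, through a planar benzylic cation, so that step is stereoconvergent in every other centre of its precursors.

Key step: step 9

Assumption: the (4R)-configured Rh(II) carboxamidate of step 4 is taken to give the (1S,5R,6R) lactone, by the facial preference known for simpler allylic diazoacetates; the enantiomeric catalyst is the remedy if the sense were reversed.

**Route**

Step 1
Reactants: 1 methyl (E)-ferulate [methyl (E)-3-(4-hydroxy-3-methoxyphenyl)prop-2-enoate]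
Product: 2 methyl (E)-3-[4-(tert-butyldimethylsilyloxy)-3-methoxyphenyl]prop-2-enoate
Conditions: TBSCl, imidazole, DMF, rt
Reagents that add atoms: tert-butyldimethylsilyl chloride, CC(C)(C)[Si](C)(C)Cl
Why: Imidazole-promoted silylation masks the phenol, which would otherwise quench DIBAL-H and later insert into the rhodium carbenoid.

Step 2
Reactants: 2 methyl (E)-3-[4-(tert-butyldimethylsilyloxy)-3-methoxyphenyl]prop-2-enoate
Product: 3 (E)-3-[4-(tert-butyldimethylsilyloxy)-3-methoxyphenyl]prop-2-en-1-ol
Conditions: DIBAL-H (2.2 equiv), CH2Cl2, −78 °C; Rochelle salt work-up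
Reagents that add atoms: none
Why: DIBAL-H 1,2-reduction of the enoate should give the (E)-allylic alcohol without touching the aryl silyl ether or the alkene geometry.

Step 3
Reactants: 3 (E)-3-[4-(tert-butyldimethylsilyloxy)-3-methoxyphenyl]prop-2-en-1-ol
Product: 5 (E)-3-[4-(tert-butyldimethylsilyloxy)-3-methoxyphenyl]prop-2-en-1-yl 2-diazoacetate, via glyoxylate tosylhydrazone ester 4 (not isolated)
Conditions: TsNHN=CHCOCl, PhNMe2, CH2Cl2, 0 °C; then Et3N, 0 °C → rt
Reagents that add atoms: glyoxylic acid chloride p-toluenesulfonylhydrazone, Cc1ccc(cc1)S(=O)(=O)NN=CC(Cl)=O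
Why: Acylation by the glyoxylyl chloride tosylhydrazone followed by Bamford–Stevens-type loss of sulfinate gives the allylic diazoacetate under basic conditions that spare the ionisable cinnamyl ester.

Step 4
Reactants: 5 (E)-3-[4-(tert-butyldimethylsilyloxy)-3-methoxyphenyl]prop-2-en-1-yl 2-diazoacetate
Product: 6 (1S,5R,6R)-6-[4-(tert-butyldimethylsilyloxy)-3-methoxyphenyl]-3-oxabicyclo[3.1.0]hexan-2-one
Conditions: Rh2(4R-MPPIM)4 (1 mol%), CH2Cl2, reflux, slow addition of 5
Reagents that add atoms: none
Why: Intramolecular Rh(II)-carbenoid cyclopropanation of an allylic diazoacetate transfers the (E)-alkene geometry stereospecifically (aryl exo, ring fusion necessarily cis), and the chiral carboxamidate ligand sphere selects the alkene face and so fixes the absolute configuration of the carbon that becomes C2.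

Step 5
Reactants: 6 (1S,5R,6R)-6-[4-(tert-butyldimethylsilyloxy)-3-methoxyphenyl]-3-oxabicyclo[3.1.0]hexan-2-one
Product: 8 [(1R,2S,3R)-3-[4-(tert-butyldimethylsilyloxy)-3-methoxyphenyl]-2-[methoxy(methyl)carbamoyl]cyclopropyl]methyl acetate, via chloromagnesium alkoxide 7 (not isolated)
Conditions: MeNH(OMe)·HCl, i-PrMgCl, THF, −20 °C; then Ac2O, DMAP (cat.), −20 °C → rt
Reagents that add atoms: N,O-dimethylhydroxylamine hydrochloride, CNOC.Cl; acetic anhydride, CC(=O)OC(C)=O
Why: Weinreb aminolysis of the lactone by the magnesium amide frees the primary alkoxide, which is acetylated in the same flask before it can relactonise, so the two lactone carbons are differentiated as amide (future CHO) and acetate (final CH2OAc) with the three ring stereocentres unchanged.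

Step 6
Reactants: 8 [(1R,2S,3R)-3-[4-(tert-butyldimethylsilyloxy)-3-methoxyphenyl]-2-[methoxy(methyl)carbamoyl]cyclopropyl]methyl acetate
Product: 9 [(1R,2S,3R)-3-[4-(tert-butyldimethylsilyloxy)-3-methoxyphenyl]-2-formylcyclopropyl]methyl acetate
Conditions: Cp2Zr(H)Cl (1.5 equiv), THF, rt
Reagents that add atoms: none
Why: Schwartz reagent reduces the tertiary Weinreb amide to the aldehyde through a stable zirconium hemiaminal and should leave the acetate, the silyl ether and the cyclopropane untouched.

Step 7
Reactants: 10 vanillin (4-hydroxy-3-methoxybenzaldehyde)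
Product: 11 3-methoxy-4-(triisopropylsilyloxy)benzaldehyde
Conditions: TIPSCl, imidazole, DMF, rt
Reagents that add atoms: triisopropylsilyl chloride, CC(C)[Si](Cl)(C(C)C)C(C)C
Why: Imidazole-promoted silylation installs a bulky TIPS ether that neither directs lithiation nor is attacked by butyllithium in step 8 and that survives the acid of step 9.

Step 8
Reactants: 11 3-methoxy-4-(triisopropylsilyloxy)benzaldehyde
Product: 15 3-methoxy-4-(triisopropylsilyloxy)-2-(trimethylsilyl)benzaldehyde, via lithium α-amino alkoxide 12 (not isolated), via C2-lithiated amino alkoxide 13 (not isolated), via C2-silylated amino alkoxide 14 (not isolated)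
Conditions: LiN(Me)CH2CH2NMe2 (from the diamine and n-BuLi), THF, −20 °C; n-BuLi (3 equiv), −20 °C; TMSCl, −78 °C → rt; H2O
Reagents that add atoms: chlorotrimethylsilane, C[Si](C)(C)Cl
Why: Directed ortho-metalation in which the in situ α-amino alkoxide protects the aldehyde and, together with the neighbouring OMe group, directs lithiation to the carbon between them, which is silylated before aqueous work-up returns the aldehyde.

Step 9
Reactants: 9 [(1R,2S,3R)-3-[4-(tert-butyldimethylsilyloxy)-3-methoxyphenyl]-2-formylcyclopropyl]methyl acetate; 15 3-methoxy-4-(triisopropylsilyloxy)-2-(trimethylsilyl)benzaldehyde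
Product: 18 [(1S,2R)-1-[4-(tert-butyldimethylsilyloxy)-3-methoxyphenyl]-3-formyl-8-methoxy-7-(triisopropylsilyloxy)-1,2-dihydronaphthalen-2-yl]methyl acetate, via tetrahydrofuran adduct 16 (not isolated), via hydroxy enal 17 (not isolated)
Conditions: 15 (1.5 equiv), pyrrolidine·TFA (20 mol%), CH2Cl2–HFIP 4:1, rt, slow addition of 9; then TFA (3 equiv), −20 → 0 °C
Reagents that add atoms: none
Why: Proposed new method: pyrrolidine turns the formyl group of 9 into an iminium ion, which makes the aryl/formyl pair a strongly polarised donor–acceptor cyclopropane; the bond between the aryl-bearing and the formyl-bearing ring carbon heterolyses to a siloxybenzyl (quinone-methide-type) cation and an enamine, the carbonyl oxygen of 15 caps the cation, and the enamine carbon closes onto the resulting oxocarbenium carbon (5-endo-trig, the known (3+2) mode of donor–acceptor cyclopropanes with aldehydes) to give 16 and the C3–C4 bond. E1cB opening of this β-alkoxy aldehyde through its enamine gives the (E)-enal 17 (C3=C4), and TFA then ionises the benzylic C1–OH so that the planar cation is attacked by the ring carbon carrying SiMe3 (6-exo-trig with respect to the quinone-methide C=C, an ipso-Friedel–Crafts closure of the carbocycle) with loss of the silyl group. The closest known reaction types are the iminium-catalysed ring opening of formylcyclopropanes by carboxylic acids, the amine-catalysed oxa-Michael/aldol condensation of salicylaldehydes with enals to 2H-chromene-3-carbaldehydes (this is its all-carbon homologue), the acid-induced rearrangement of 2,5-diaryltetrahydrofurans to 1-aryl-1,2-dihydronaphthalenes, and the silicon-directed Pictet–Spengler cyclisation. C2 is not touched; C1 is set in the last closure, where the aryl group takes the face anti to the C2 acetoxymethyl group (both pseudo-axial, clear of the peri OMe group and of the C3 formyl group), so every stereoisomer of 9, 16 and 17 at the other centres is funnelled into the trans-(1S,2R) product. The step needs closure at the carbon between the side chain and OMe instead of the free position para to OMe, which the ipso-directing silyl group secures, and ring closure faster than loss of the C2 proton from the cation, for which the intramolecular six-ring closure and reversible capture of the cation by the neighbouring acetate stand.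

Step 10
Reactants: 18 [(1S,2R)-1-[4-(tert-butyldimethylsilyloxy)-3-methoxyphenyl]-3-formyl-8-methoxy-7-(triisopropylsilyloxy)-1,2-dihydronaphthalen-2-yl]methyl acetate
Product: 19 [(1S,2R)-3-formyl-7-hydroxy-1-(4-hydroxy-3-methoxyphenyl)-8-methoxy-1,2-dihydronaphthalen-2-yl]methyl acetate
Conditions: Et3N·3HF, THF, 0 °C → rt
Reagents that add atoms: none
Why: Fluoride-mediated desilylation cleaves both aryl silyl ethers under near-neutral conditions that should leave the primary acetate, the enal and the two non-enolisable stereocentres alone, and any material that lost its TBS group in step 9 converges here.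

**Compound list**

1 | methyl (E)-ferulate | COC(=O)/C=C/c1ccc(O)c(OC)c1 | starting material
2 | methyl (E)-3-[4-(tert-butyldimethylsilyloxy)-3-methoxyphenyl]prop-2-enoate | COC(=O)/C=C/c1ccc(O[Si](C)(C)C(C)(C)C)c(OC)c1 | intermediate
3 | (E)-3-[4-(tert-butyldimethylsilyloxy)-3-methoxyphenyl]prop-2-en-1-ol | OC/C=C/c1ccc(O[Si](C)(C)C(C)(C)C)c(OC)c1 | intermediate
4 | glyoxylate p-toluenesulfonylhydrazone ester of 3 (not isolated) | Cc1ccc(cc1)S(=O)(=O)NN=CC(=O)OC/C=C/c1ccc(O[Si](C)(C)C(C)(C)C)c(OC)c1 | intermediate
5 | (E)-3-[4-(tert-butyldimethylsilyloxy)-3-methoxyphenyl]prop-2-en-1-yl 2-diazoacetate | [N-]=[N+]=CC(=O)OC/C=C/c1ccc(O[Si](C)(C)C(C)(C)C)c(OC)c1 | intermediate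
6 | (1S,5R,6R)-6-[4-(tert-butyldimethylsilyloxy)-3-methoxyphenyl]-3-oxabicyclo[3.1.0]hexan-2-one | O=C1OC[C@@H]2[C@@H](c3ccc(O[Si](C)(C)C(C)(C)C)c(OC)c3)[C@H]12 | intermediate
7 | chloromagnesium alkoxide of (1S,2R,3R)-3-[4-(tert-butyldimethylsilyloxy)-3-methoxyphenyl]-2-(hydroxymethyl)-N-methoxy-N-methylcyclopropane-1-carboxamide (not isolated) | CON(C)C(=O)[C@@H]1[C@H](CO[Mg]Cl)[C@H]1c1ccc(O[Si](C)(C)C(C)(C)C)c(OC)c1 | intermediate
8 | [(1R,2S,3R)-3-[4-(tert-butyldimethylsilyloxy)-3-methoxyphenyl]-2-[methoxy(methyl)carbamoyl]cyclopropyl]methyl acetate | CON(C)C(=O)[C@@H]1[C@H](COC(C)=O)[C@H]1c1ccc(O[Si](C)(C)C(C)(C)C)c(OC)c1 | intermediate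
9 | [(1R,2S,3R)-3-[4-(tert-butyldimethylsilyloxy)-3-methoxyphenyl]-2-formylcyclopropyl]methyl acetate (CHO and CH2OAc cis, aryl trans to both) | O=C[C@@H]1[C@H](COC(C)=O)[C@H]1c1ccc(O[Si](C)(C)C(C)(C)C)c(OC)c1 | intermediate
10 | vanillin | O=Cc1ccc(O)c(OC)c1 | starting material
11 | 3-methoxy-4-(triisopropylsilyloxy)benzaldehyde | O=Cc1ccc(O[Si](C(C)C)(C(C)C)C(C)C)c(OC)c1 | intermediate
12 | lithium α-amino alkoxide of 11 with N,N,N'-trimethylethylenediamine (not isolated) | [Li]OC(N(C)CCN(C)C)c1ccc(O[Si](C(C)C)(C(C)C)C(C)C)c(OC)c1 | intermediate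
13 | C2-lithiated α-amino alkoxide (not isolated) | [Li]OC(N(C)CCN(C)C)c1ccc(O[Si](C(C)C)(C(C)C)C(C)C)c(OC)c1[Li] | intermediate
14 | C2-trimethylsilylated α-amino alkoxide (not isolated) | [Li]OC(N(C)CCN(C)C)c1ccc(O[Si](C(C)C)(C(C)C)C(C)C)c(OC)c1[Si](C)(C)C | intermediate
15 | 3-methoxy-4-(triisopropylsilyloxy)-2-(trimethylsilyl)benzaldehyde | O=Cc1ccc(O[Si](C(C)C)(C(C)C)C(C)C)c(OC)c1[Si](C)(C)C | intermediate
16 | [2-[4-(tert-butyldimethylsilyloxy)-3-methoxyphenyl]-4-formyl-5-[3-methoxy-4-(triisopropylsilyloxy)-2-(trimethylsilyl)phenyl]oxolan-3-yl]methyl acetate, oxolane C3 configured as the CH2OAc-bearing carbon of 9, other ring centres as a mixture (not isolated) | O=CC1[C@H](COC(C)=O)C(c2ccc(O[Si](C)(C)C(C)(C)C)c(OC)c2)OC1c1ccc(O[Si](C(C)C)(C(C)C)C(C)C)c(OC)c1[Si](C)(C)C | intermediate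
17 | [(E)-1-[4-(tert-butyldimethylsilyloxy)-3-methoxyphenyl]-3-formyl-1-hydroxy-4-[3-methoxy-4-(triisopropylsilyloxy)-2-(trimethylsilyl)phenyl]but-3-en-2-yl]methyl acetate, C2 configured as in 9, both epimers at the carbinol carbon (not isolated) | O=C/C(=C/c1ccc(O[Si](C(C)C)(C(C)C)C(C)C)c(OC)c1[Si](C)(C)C)[C@H](COC(C)=O)C(O)c1ccc(O[Si](C)(C)C(C)(C)C)c(OC)c1 | intermediate
18 | [(1S,2R)-1-[4-(tert-butyldimethylsilyloxy)-3-methoxyphenyl]-3-formyl-8-methoxy-7-(triisopropylsilyloxy)-1,2-dihydronaphthalen-2-yl]methyl acetate | COc1cc([C@H]2c3c(ccc(O[Si](C(C)C)(C(C)C)C(C)C)c3OC)C=C(C=O)[C@@H]2COC(C)=O)ccc1O[Si](C)(C)C(C)(C)C | intermediate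
19 | [(1S,2R)-3-formyl-7-hydroxy-1-(4-hydroxy-3-methoxyphenyl)-8-methoxy-1,2-dihydronaphthalen-2-yl]methyl acetate | COc1cc([C@H]2c3c(ccc(O)c3OC)C=C(C=O)[C@@H]2COC(C)=O)ccc1O | target

**Step count and risks**

Total steps: 10 (steps 1–6 for the cyclopropane aldehyde, steps 7–8 for the silylated aldehyde, steps 9–10). Longest linear sequence: 8 (steps 1–6, 9, 10).

Steps most likely to fail:

1. Step 9 (Proposed new method). Three processes may defeat it. The ring-opened benzylic cation may lose the C2 proton, giving a styrene and, on re-protonation, erosion of the C2 configuration. The cyclopropane aldehyde may self-condense or isomerise to a dihydrofuran faster than it is captured by 15. Protodesilylation may occur ahead of ring closure, followed by closure para to OMe. Fallback with known chemistry, from lactone 6 (with 15) back to 18: lactone 6 is hydrogenolysed at the benzylic cyclopropane bond next to the carbonyl group (H2, Pd/C, EtOAc) to the (R)-β-benzyl butyrolactone F1. Its lithium enolate (LiHMDS, THF, −78 °C) adds to 15 to give the aldol adduct F2, which is dehydrated (TsOH cat., toluene, 80 °C) to the (E)-arylidene lactone F3. Oxidative cyclisation with DDQ in TFA/CH2Cl2 at 0 °C (benzylic hydride abstraction, then silicon-directed ipso ring closure) gives the trans-dihydronaphthalene lactone F4. Weinreb aminolysis (MeNH(OMe)·HCl, AlMe3) opens it to the hydroxy Weinreb amide F5, acetylation (Ac2O, pyridine) gives the acetoxy Weinreb amide F6, and Cp2Zr(H)Cl reduces it to 18.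

2. Step 4. Facial selectivity of the carbenoid addition may be insufficient or of the opposite sense with this electron-rich cinnamyl system, or carbene dimerisation may compete. Fallback, from lactone 6 of any enantiomeric purity (an achiral Rh(II) carboxylate then suffices in step 4) back to 9: LiBH4 in THF reduces 6 to the meso diol F7, in which the chirality of 6 is erased. Lipase-catalysed monoacetylation with vinyl acetate desymmetrises it to the monoacetate F8. Dess–Martin oxidation of the remaining hydroxymethyl group gives 9, so steps 5 and 6 are replaced as well.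

3. Step 8. Lithiation may occur at a ring position other than the one between the aldehyde-derived group and OMe, or butyllithium may attack the aryl silyl ether. Fallback, from commercial material back to 18, replacing the ipso-directing silyl group by a blocking group: 6-bromovanillin F9 is silylated (TIPSCl, imidazole) to its TIPS ether F10, which is used in step 9 in place of 15. With the position para to OMe blocked by bromine, the annulation (through the bromo analogues of 16 and 17, tetrahydrofuran adduct F11 and hydroxy enal F12) can close only at the free carbon between the side chain and OMe and gives the 5-bromo analogue of 18 F13. Palladium-catalysed formate reduction (Pd(OAc)2, PPh3, HCO2H, Et3N, DMF) removes the bromine and returns to 18.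

**Further compounds**

F1 | step 9 | (R)-4-[[4-(tert-butyldimethylsilyloxy)-3-methoxyphenyl]methyl]oxolan-2-one | O=C1C[C@H](CO1)Cc1ccc(O[Si](C)(C)C(C)(C)C)c(OC)c1
F2 | step 9 | (4R)-4-[[4-(tert-butyldimethylsilyloxy)-3-methoxyphenyl]methyl]-3-[hydroxy[3-methoxy-4-(triisopropylsilyloxy)-2-(trimethylsilyl)phenyl]methyl]oxolan-2-one (aldol adduct, new centres as formed) | O=C1OC[C@H](Cc2ccc(O[Si](C)(C)C(C)(C)C)c(OC)c2)C1C(O)c1ccc(O[Si](C(C)C)(C(C)C)C(C)C)c(OC)c1[Si](C)(C)C
F3 | step 9 | (3E,4R)-4-[[4-(tert-butyldimethylsilyloxy)-3-methoxyphenyl]methyl]-3-[[3-methoxy-4-(triisopropylsilyloxy)-2-(trimethylsilyl)phenyl]methylidene]oxolan-2-one | O=C1OC[C@H](Cc2ccc(O[Si](C)(C)C(C)(C)C)c(OC)c2)/C1=C\c1ccc(O[Si](C(C)C)(C(C)C)C(C)C)c(OC)c1[Si](C)(C)C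
F4 | step 9 | (3aR,4S)-4-[4-(tert-butyldimethylsilyloxy)-3-methoxyphenyl]-5-methoxy-6-(triisopropylsilyloxy)-3a,4-dihydronaphtho[2,3-c]furan-1(3H)-one | COc1cc([C@H]2c3c(ccc(O[Si](C(C)C)(C(C)C)C(C)C)c3OC)C=C3C(=O)OC[C@H]23)ccc1O[Si](C)(C)C(C)(C)C
F5 | step 9 | hydroxy Weinreb amide corresponding to 18 (C(=O)N(Me)OMe in place of CHO, CH2OH in place of CH2OAc, same (1S,2R) centres) | COc1cc([C@H]2c3c(ccc(O[Si](C(C)C)(C(C)C)C(C)C)c3OC)C=C(C(=O)N(C)OC)[C@@H]2CO)ccc1O[Si](C)(C)C(C)(C)C
F6 | step 9 | acetoxy Weinreb amide corresponding to 18 (C(=O)N(Me)OMe in place of CHO) | COc1cc([C@H]2c3c(ccc(O[Si](C(C)C)(C(C)C)C(C)C)c3OC)C=C(C(=O)N(C)OC)[C@@H]2COC(C)=O)ccc1O[Si](C)(C)C(C)(C)C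
F7 | step 4 | meso-[3-[4-(tert-butyldimethylsilyloxy)-3-methoxyphenyl]cyclopropane-1,2-diyl]dimethanol (hydroxymethyl groups cis, aryl trans to both) | OC[C@@H]1[C@H](CO)[C@H]1c1ccc(O[Si](C)(C)C(C)(C)C)c(OC)c1
F8 | step 4 | [(1R,2S,3S)-3-[4-(tert-butyldimethylsilyloxy)-3-methoxyphenyl]-2-(hydroxymethyl)cyclopropyl]methyl acetate | OC[C@@H]1[C@H](COC(C)=O)[C@H]1c1ccc(O[Si](C)(C)C(C)(C)C)c(OC)c1
F9 | step 8 | 6-bromovanillin (2-bromo-4-hydroxy-5-methoxybenzaldehyde) | O=Cc1cc(OC)c(O)cc1Br
F10 | step 8 | 2-bromo-5-methoxy-4-(triisopropylsilyloxy)benzaldehyde | O=Cc1cc(OC)c(O[Si](C(C)C)(C(C)C)C(C)C)cc1Br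
F11 | step 8 | [5-[2-bromo-5-methoxy-4-(triisopropylsilyloxy)phenyl]-2-[4-(tert-butyldimethylsilyloxy)-3-methoxyphenyl]-4-formyloxolan-3-yl]methyl acetate (bromo analogue of 16) | O=CC1[C@H](COC(C)=O)C(c2ccc(O[Si](C)(C)C(C)(C)C)c(OC)c2)OC1c1cc(OC)c(O[Si](C(C)C)(C(C)C)C(C)C)cc1Br
F12 | step 8 | [(E)-4-[2-bromo-5-methoxy-4-(triisopropylsilyloxy)phenyl]-1-[4-(tert-butyldimethylsilyloxy)-3-methoxyphenyl]-3-formyl-1-hydroxybut-3-en-2-yl]methyl acetate (bromo analogue of 17) | O=C/C(=C/c1cc(OC)c(O[Si](C(C)C)(C(C)C)C(C)C)cc1Br)[C@H](COC(C)=O)C(O)c1ccc(O[Si](C)(C)C(C)(C)C)c(OC)c1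
F13 | step 8 | [(1S,2R)-5-bromo-1-[4-(tert-butyldimethylsilyloxy)-3-methoxyphenyl]-3-formyl-8-methoxy-7-(triisopropylsilyloxy)-1,2-dihydronaphthalen-2-yl]methyl acetate | COc1cc([C@H]2c3c(c(Br)cc(O[Si](C(C)C)(C(C)C)C(C)C)c3OC)C=C(C=O)[C@@H]2COC(C)=O)ccc1O[Si](C)(C)C(C)(C)C
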